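## Structural features

- The target 13 is (4S)-5,7-dihydroxy-8-[3-(4-methoxyphenyl)propanoyl]-4-phenyl-3,4-dihydro-2H-chromen-2-one. A pentasubstituted benzene ring A (C4a, C5, C6, C7, C8, C8a) is fused to a six-membered aryl lactone (O1, C2, C3, C4). C4 carries a phenyl group and C8 carries a dihydrochalcone-type acyl chain.
- The only stereocenter is the diarylmethine C4. The descriptor in the SMILES is read as S (CIP order C4a > phenyl > C3 > H).
- Ring A is an acylphloroglucinol. Oxygens on C5, C7 and C8a alternate with carbon-substituted C4a, C6 and C8, and the acyl carbonyl on C8 continues the alternation. This is the pattern of a folded tetraketide built from a 3-(4-methoxyphenyl)propanoyl starter and three acetate units.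
- The real difficulty is regiochemical, not only stereochemical. In a preformed acylphloroglucinol the two free ring carbons are equivalent, and the carbon that is alkylated lies between two different hydroxyls. The target needs the lactone on the C8a oxygen, which is ortho to the ketone, chelated and the less nucleophilic one, and not on the C5 oxygen.
- Fragile groups are the aryl lactone (opened by alkoxide or hydroxide and able to migrate to a neighbouring free phenol) and the electron-rich ring A (oxidation, retro-Friedel–Crafts in strong acid). The aryl methyl ether must survive every deprotection, so a methyl ether cannot serve as a temporary mask.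
- The key step exploits the 1,3,5-oxygen pattern of ring A. Ring A is made from a 2-pyrone whose C2, C3, C4, C5, C6 and side-chain CH2 become C8a, C4a, C5, C6, C7 and C8. In the pyrone the three future ring oxygens are chemically different (carbonyl oxygen, ether oxygen, ring oxygen), and there is a single nucleophilic carbon (C3) on which C4 can be set.

## Logic of the disconnections

**13 to 12.** The O–CH2Ph bond on the C5 oxygen is cut. The benzyl group is the only protecting group of the route. It keeps the C5 oxygen distinct from the C8a oxygen until the lactone exists. The forward step must be neutral so that the lactone does not migrate; hydrogenolysis meets this and spares the methyl ether.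

**12 to 11.** The lactone bond O1–C2 is cut to a phenol and a methyl ester. The gain is a base-stable open form that can pass through the ring-forming step. The demand is that only the C8a hydroxyl can reach the ester, which the C5 benzyl ether guarantees.

**11 to 9 (key).** The C8–C8a bond of ring A is cut, which unfolds the benzene ring into the 2-pyrone 9 via the open chain 10. In one sentence: ring A is closed last, by a Claisen condensation of C8 onto C8a within a pyrone-masked tetraketide that already carries C4. The gain is large. A pentasubstituted arene with three differentiated oxygens becomes a 3,4,6-trisubstituted 2-pyrone, and the ortho or para lactone question disappears because the oxygens are never equivalent. The forward step must choose Claisen over aldol closure and must leave C4 untouched.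

**9 to 8.** The benzyl ether on the pyrone O4 is cut. The forward step must alkylate O4 and not the carbonyl oxygen of the ambident pyronate or the active methylene.

**8 to 6.** The methyl ester C–O bond and the acid oxidation level are removed, back to the lactol 6 through the enol lactone 7. The gain is that C4 can come from an aldehyde-level Michael acceptor. The forward step needs an oxidant that spares the side-chain ketone and the anisole.

**6 to 3 and 4.** The C4–C4a bond (pyrone C3 to the β-carbon of the enal) and the hemiacetal C–O bond are cut. This is the stereo-defining disconnection. Compound 3 has one nucleophilic carbon, so there is no site selectivity to solve, and the catalyst sets the absolute configuration.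

**3 to 1 and 2.** The bond between the side-chain CH2 and the ketone carbon is cut, a Claisen acylation of the dianion of 1. This attaches the starter unit of the tetraketide. The forward step needs the methyl carbanion to be the reacting site.

## Other disconnections considered

**Alternative 1:** (the first that comes to mind) Cut C4–C4a and O1–C2. Forward: acid-promoted hydroarylation and lactonisation of 3-(4-methoxyphenyl)-1-(2,4,6-trihydroxyphenyl)propan-1-one A1 with cinnamic acid, or its iminium-catalysed variant with cinnamaldehyde followed by oxidation. It is short, but the hard question is left open: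
- After C-alkylation the side chain sits between a chelated hydroxyl ortho to the ketone and a free, more acidic para hydroxyl. The para hydroxyl is the better nucleophile, so the isomer (4S)-5,7-dihydroxy-6-[3-(4-methoxyphenyl)propanoyl]-4-phenyl-3,4-dihydro-2H-chromen-2-one A2 should compete with or dominate over the target.
- The acid variant is racemic.
- Both free ring carbons can react.

The chosen plan fixes the identity of every oxygen before ring A exists.

**Alternative 2:** Cut the C4–phenyl bond. Forward: rhodium-catalysed asymmetric 1,4-addition of PhB(OH)2 to 5,7-bis(benzyloxy)-8-[3-(4-methoxyphenyl)propanoyl]-2H-chromen-2-one A3, for example with Rh(acac)(C2H4)2 and a chiral bisphosphine. The stereocenter would be set reliably, but: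
- The regiochemical problem only moves back into the construction of A3 from an unsymmetrical acylphloroglucinol, with the same ortho or para ambiguity.
- C4 is flanked by the peri benzyloxy group on C5, which slows the addition.
- The aqueous base of the addition opens the lactone.
- Two protecting groups and a coumarin synthesis make it longer than the chosen route.

**Alternative 3:** Lactone-first folding. Cut C7–C8 of ring A in the dihydropyranone methyl 3-{(4S)-6-[4-(4-methoxyphenyl)-2-oxobutyl]-2-oxo-4-phenyl-3,4-dihydro-2H-pyran-5-yl}-3-oxopropanoate A4. Forward: Claisen closure of the side-chain methylene onto the ester, giving the target without protecting groups. A4 would come from a carbene-catalysed annulation of cinnamaldehyde with methyl 9-(4-methoxyphenyl)-3,5,7-trioxononanoate A5. This is attractive on paper, but: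
- A5 has three acidic methylenes and two enol oxygens, so the annulation has no reason to pick the one carbon and the one oxygen that are needed.
- The enol lactone of A4 cannot be expected to survive the base needed for the Claisen step (alkoxide opening, O-to-C acyl transfer to the β-keto ester carbanion).
- An aldol closure of the β-keto ester methylene onto the side-chain ketone would give a resorcylate.

That is three selectivity problems against one in the chosen plan.

Key step: step 5

Remark: 6 (and the lactols of the fallbacks) are handled as mixtures of anomers at the hemiacetal carbon; this carbon stops being a stereocenter on oxidation.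

## Route

Step 1
Reactants: 1 4-hydroxy-6-methyl-2H-pyran-2-one; 2 methyl 3-(4-methoxyphenyl)propanoate
Product: 3 4-hydroxy-6-[4-(4-methoxyphenyl)-2-oxobutyl]-2H-pyran-2-one
Conditions: LiN(i-Pr)2 (3.2 equiv), THF, −78 °C; then 2, −78 to 0 °C; 1 M HCl
Reagents that add atoms: none
Why: Claisen-type acylation of the O,C-dianion of 1 at the 6-methyl carbanion, its most basic site; the third equivalent of base takes up the more acidic product and so prevents a second acylation.

Step 2
Reactants: 3 4-hydroxy-6-[4-(4-methoxyphenyl)-2-oxobutyl]-2H-pyran-2-one; 4 (E)-cinnamaldehyde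
Product: 6 (4S)-2-hydroxy-7-[4-(4-methoxyphenyl)-2-oxobutyl]-4-phenyl-3,4-dihydro-2H,5H-pyrano[4,3-b]pyran-5-one (mixture of C2 anomers), via Michael adduct aldehyde 5 (not isolated)
Conditions: (S)-2-[diphenyl(trimethylsilyloxy)methyl]pyrrolidine (20 mol %), CH2Cl2, 0 °C to rt
Reagents that add atoms: none
Why: Iminium-catalysed Michael addition followed by hemiacetalisation, a reaction type established for 4-hydroxy-2-pyrones and cinnamaldehyde-type enals; pyrone C3 is the only nucleophilic carbon. In the E-iminium ion of 4 the diphenyl(silyloxy)methyl group of the S catalyst covers the Re face of the β-carbon, so C3 should add to the Si face and set C4 as S (order pyrone carbon > phenyl > CH2 > H).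

Step 3
Reactants: 6 (4S)-2-hydroxy-7-[4-(4-methoxyphenyl)-2-oxobutyl]-4-phenyl-3,4-dihydro-2H,5H-pyrano[4,3-b]pyran-5-one
Product: 8 methyl (3S)-3-{4-hydroxy-6-[4-(4-methoxyphenyl)-2-oxobutyl]-2-oxo-2H-pyran-3-yl}-3-phenylpropanoate, via enol lactone 7 (not isolated)
Conditions: PhI(OAc)2 (1.2 equiv), TEMPO (10 mol %), CH2Cl2, rt; then MeOH, Et3N, rt; dilute HCl work-up
Reagents that add atoms: methanol, CO
Why: Oxoammonium (TEMPO/PhI(OAc)2) oxidation of the lactol to the lactone, both anomers converging; 7 is an acyl derivative of a vinylogous acid (leaving group pKa about 5) and should be opened by methanol at the acyl carbon under mild base, which leaves C4 untouched.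

Step 4
Reactants: 8 methyl (3S)-3-{4-hydroxy-6-[4-(4-methoxyphenyl)-2-oxobutyl]-2-oxo-2H-pyran-3-yl}-3-phenylpropanoate
Product: 9 methyl (3S)-3-{4-(benzyloxy)-6-[4-(4-methoxyphenyl)-2-oxobutyl]-2-oxo-2H-pyran-3-yl}-3-phenylpropanoate
Conditions: BnOH, PPh3, diisopropyl azodicarboxylate, THF, 0 °C to rt
Reagents that add atoms: benzyl alcohol, OCc1ccccc1
Why: Mitsunobu etherification; only the 4-hydroxyl (pKa about 5) is acidic enough to be engaged, the side-chain active methylene is not, and 4-hydroxy-2-pyrones are alkylated at O4 under these conditions, which keeps the 2-pyrone form needed in step 5.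

Step 5
Reactants: 9 methyl (3S)-3-{4-(benzyloxy)-6-[4-(4-methoxyphenyl)-2-oxobutyl]-2-oxo-2H-pyran-3-yl}-3-phenylpropanoate
Product: 11 methyl (3S)-3-{6-(benzyloxy)-2,4-dihydroxy-3-[3-(4-methoxyphenyl)propanoyl]phenyl}-3-phenylpropanoate, via ring-opened diketo diester 10 (not isolated)
Conditions: Mg(OMe)2 (6 equiv), MeOH, 65 °C; then 1 M HCl, 0 °C
Reagents that add atoms: none
Why: Biomimetic Claisen-type recyclisation of a 6-(2-oxoalkyl)-2-pyrone into an acylphloroglucinol, the magnesium methoxide reaction of pyrone-masked polyketides, applied here to a 3-alkyl-4-benzyloxy member. Methoxide adds to the lactone carbonyl C2 of 9 and the C2–O1 bond breaks, giving the open magnesium diketonate 10, in which the new methyl ester and the 3,5-dioxo chain stay cis on the enol-ether double bond because both come from the ring. The doubly activated methylene between the two ketones (future C8) then attacks that ester carbonyl (future C8a) in a 6-(enolexo)-exo-trig closure, methoxide leaves, and enolisation of the cyclic trione gives aromatic ring A; aromatisation makes the sequence irreversible, whereas pyrone opening and reclosure are reversible. The selectivity needed is Claisen over aldol: the only aldol donor that could reach a ketone is the former pyrone C3, which is fully substituted and locked as an enol ether, so an aldol adduct could not aromatise and the resorcylate channel is closed. The oxygens are delivered without ambiguity: the pyrone carbonyl oxygen becomes the C8a phenol, the pyrone ring oxygen becomes the C7 phenol, and the benzyloxy group stays on C5. No stereocenter is formed; C4 is a spectator whose hydrogen is not acidic, and because C4a is a vinyl and then an aryl carbon throughout there is no retro-Michael path, so the S configuration from step 2 should be retained. The side-chain methyl ester matches the alkoxide and is out of reach of the carbanion (eight-membered transition state).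

Step 6
Reactants: 11 methyl (3S)-3-{6-(benzyloxy)-2,4-dihydroxy-3-[3-(4-methoxyphenyl)propanoyl]phenyl}-3-phenylpropanoate
Product: 12 (4S)-5-(benzyloxy)-7-hydroxy-8-[3-(4-methoxyphenyl)propanoyl]-4-phenyl-3,4-dihydro-2H-chromen-2-one
Conditions: TsOH·H2O (10 mol %), toluene, 4 Å molecular sieves, 80 °C
Reagents that add atoms: none
Why: Acid-catalysed lactonisation (intramolecular transesterification) to the six-membered aryl lactone; the C5 oxygen is benzylated and the C7 hydroxyl cannot reach the ester, so only the C8a hydroxyl can close, and removal of methanol drives the reaction.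

Step 7
Reactants: 12 (4S)-5-(benzyloxy)-7-hydroxy-8-[3-(4-methoxyphenyl)propanoyl]-4-phenyl-3,4-dihydro-2H-chromen-2-one
Product: 13 (4S)-5,7-dihydroxy-8-[3-(4-methoxyphenyl)propanoyl]-4-phenyl-3,4-dihydro-2H-chromen-2-one
Conditions: H2 (1 atm), Pd/C (10 wt % Pd), EtOAc, rt
Reagents that add atoms: none
Why: Hydrogenolysis of the benzyl aryl ether over palladium on carbon; the chelated aryl ketone, the lactone and the methyl ether should be inert, and the neutral medium avoids migration of the lactone to the freed C5 hydroxyl.

## Compound list

1 | 4-hydroxy-6-methyl-2H-pyran-2-one | Cc1cc(O)cc(=O)o1 | starting material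
2 | methyl 3-(4-methoxyphenyl)propanoate | COC(=O)CCc1ccc(OC)cc1 | starting material
3 | 4-hydroxy-6-[4-(4-methoxyphenyl)-2-oxobutyl]-2H-pyran-2-one | COc1ccc(CCC(=O)Cc2cc(O)cc(=O)o2)cc1 | intermediate
4 | (E)-cinnamaldehyde | O=C/C=C/c1ccccc1 | starting material
5 | (3S)-3-{4-hydroxy-6-[4-(4-methoxyphenyl)-2-oxobutyl]-2-oxo-2H-pyran-3-yl}-3-phenylpropanal | COc1ccc(CCC(=O)Cc2cc(O)c([C@@H](CC=O)c3ccccc3)c(=O)o2)cc1 | intermediate
6 | (4S)-2-hydroxy-7-[4-(4-methoxyphenyl)-2-oxobutyl]-4-phenyl-3,4-dihydro-2H,5H-pyrano[4,3-b]pyran-5-one (C2 anomers) | COc1ccc(CCC(=O)Cc2cc3OC(O)C[C@@H](c4ccccc4)c3c(=O)o2)cc1 | intermediate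
7 | (4S)-7-[4-(4-methoxyphenyl)-2-oxobutyl]-4-phenyl-3,4-dihydro-2H,5H-pyrano[4,3-b]pyran-2,5-dione | COc1ccc(CCC(=O)Cc2cc3OC(=O)C[C@@H](c4ccccc4)c3c(=O)o2)cc1 | intermediate
8 | methyl (3S)-3-{4-hydroxy-6-[4-(4-methoxyphenyl)-2-oxobutyl]-2-oxo-2H-pyran-3-yl}-3-phenylpropanoate | COc1ccc(CCC(=O)Cc2cc(O)c([C@@H](CC(=O)OC)c3ccccc3)c(=O)o2)cc1 | intermediate
9 | methyl (3S)-3-{4-(benzyloxy)-6-[4-(4-methoxyphenyl)-2-oxobutyl]-2-oxo-2H-pyran-3-yl}-3-phenylpropanoate | COc1ccc(CCC(=O)Cc2cc(OCc3ccccc3)c([C@@H](CC(=O)OC)c3ccccc3)c(=O)o2)cc1 | intermediate
10 | dimethyl (2E,3S)-2-[1-(benzyloxy)-7-(4-methoxyphenyl)-3,5-dioxoheptylidene]-3-phenylpentanedioate | COC(=O)C[C@@H](c1ccccc1)/C(C(=O)OC)=C(\OCc1ccccc1)CC(=O)CC(=O)CCc1ccc(OC)cc1 | intermediate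
11 | methyl (3S)-3-{6-(benzyloxy)-2,4-dihydroxy-3-[3-(4-methoxyphenyl)propanoyl]phenyl}-3-phenylpropanoate | COc1ccc(CCC(=O)c2c(O)cc(OCc3ccccc3)c([C@@H](CC(=O)OC)c3ccccc3)c2O)cc1 | intermediate
12 | (4S)-5-(benzyloxy)-7-hydroxy-8-[3-(4-methoxyphenyl)propanoyl]-4-phenyl-3,4-dihydro-2H-chromen-2-one | COc1ccc(CCC(=O)c2c(O)cc(OCc3ccccc3)c3c2OC(=O)C[C@H]3c2ccccc2)cc1 | intermediate
13 | (4S)-5,7-dihydroxy-8-[3-(4-methoxyphenyl)propanoyl]-4-phenyl-3,4-dihydro-2H-chromen-2-one | COc1ccc(CCC(=O)c2c(O)cc(O)c3c2OC(=O)C[C@H]3c2ccccc2)cc1 | target

## Step count and least certain steps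

Total step count: 7. Longest linear sequence: 7 steps (1 to 13).

**Step 5 (key step).** The ester carbonyl of 10 is hindered by the C3 substituent and deactivated as a vinylogous carbonate, so the Claisen closure may be slow. The open chain could then be diverted by exchange of benzyloxide for methoxide through addition–elimination at the enol-ether carbon, or by O-cyclisation of a ketone enolate onto that carbon with loss of benzyl alcohol. A first remedy within the step is an alkoxide matched to the ether. The fallback moves the ring construction ahead of the stereocenter, where the pyrone is unhindered. It sets out from 3 and comes back at 12.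
- 3 is benzylated at O4 under Mitsunobu conditions to 4-(benzyloxy)-6-[4-(4-methoxyphenyl)-2-oxobutyl]-2H-pyran-2-one F1.
- F1 is recyclised with a benzyloxide base (NaOCH2Ph in BnOH/THF, so that any exchange is degenerate) to 1-[4-(benzyloxy)-2,6-dihydroxyphenyl]-3-(4-methoxyphenyl)propan-1-one F2.
- F2 has two equivalent ring carbons, each flanked by one free hydroxyl and the benzyl ether. It is combined with 4 under the catalyst of step 2 (iminium-catalysed Friedel–Crafts alkylation and hemiacetalisation) to give 1-[(4S)-5-(benzyloxy)-2,7-dihydroxy-4-phenyl-3,4-dihydro-2H-chromen-8-yl]-3-(4-methoxyphenyl)propan-1-one F3.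
- F3 is oxidised with Ag2CO3 on Celite to 12.

**Step 2.** The secondary amine may be sequestered by condensation with the activated side-chain ketone of 3, and 1,2-addition followed by electrocyclisation to a 2H-pyran may compete with 1,4-addition. Either would lower conversion and enantiomeric purity. The fallback runs the Michael step on the parent pyrone and attaches the chain afterwards. It sets out from 1 and 4 and comes back at 6.
- 1 and 4 with the same catalyst give (4S)-2-hydroxy-7-methyl-4-phenyl-3,4-dihydro-2H,5H-pyrano[4,3-b]pyran-5-one F4.
- F4 with MeOH and catalytic TsOH gives the methyl acetal (4S)-2-methoxy-7-methyl-4-phenyl-3,4-dihydro-2H,5H-pyrano[4,3-b]pyran-5-one F5, which has no acidic hydroxyl and no ester.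
- F5 is deprotonated at the 7-methyl group with LiN(i-Pr)2 and acylated with 2 to give (4S)-2-methoxy-7-[4-(4-methoxyphenyl)-2-oxobutyl]-4-phenyl-3,4-dihydro-2H,5H-pyrano[4,3-b]pyran-5-one F6.
- Aqueous HCl in THF hydrolyses the acetal of F6 to 6.

**Step 1.** Proton transfer from the enolisable ester 2 to the dianion may return 1, with self-condensation of 2. The fallback replaces the acylation by an aldol addition and an oxidation. It sets out from 1 and comes back at 3.
- The dianion of 1 adds to commercial 3-(4-methoxyphenyl)propanal (addition to an aldehyde outruns enolisation) to give racemic 4-hydroxy-6-[2-hydroxy-4-(4-methoxyphenyl)butyl]-2H-pyran-2-one F7.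
- F7 is oxidised to 3 with 1,1,1-triacetoxy-1,1-dihydro-1,2-benziodoxol-3(1H)-one.

**Step 4.** The ambident pyronate may be alkylated at the carbonyl oxygen (giving a 2-benzyloxy-4-pyranone), or the active methylene may be C-alkylated. The fallback postpones the differentiation of the oxygens until ring A exists and uses chelation for it. It sets out from 8 and comes back at 11.
- 8 is recyclised with Mg(OMe)2 in MeOH, the classical substrate type with a free 4-hydroxyl, to methyl (3S)-3-{2,4,6-trihydroxy-3-[3-(4-methoxyphenyl)propanoyl]phenyl}-3-phenylpropanoate F8.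
- In F8 the hydroxyl para to the ketone is the only one that is not chelated and is the most acidic. One equivalent of BnBr with K2CO3 in acetone should alkylate it selectively to give 11.

**Step 6.** The acid-catalysed transesterification may stall, because the C8a hydroxyl is chelated to the ketone, or may be accompanied by loss or migration of the benzyl group at 80 °C. The fallback activates a free acid instead. It sets out from 11 and comes back at 12.
- 11 is saponified with LiOH in THF/H2O to (3S)-3-{6-(benzyloxy)-2,4-dihydroxy-3-[3-(4-methoxyphenyl)propanoyl]phenyl}-3-phenylpropanoic acid F9.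
- F9 is closed to 12 at rt with 1-ethyl-3-(3-dimethylaminopropyl)carbodiimide hydrochloride.

## Further compounds

F1 | step 5 | 4-(benzyloxy)-6-[4-(4-methoxyphenyl)-2-oxobutyl]-2H-pyran-2-one | COc1ccc(CCC(=O)Cc2cc(OCc3ccccc3)cc(=O)o2)cc1
F2 | step 5 | 1-[4-(benzyloxy)-2,6-dihydroxyphenyl]-3-(4-methoxyphenyl)propan-1-one | COc1ccc(CCC(=O)c2c(O)cc(OCc3ccccc3)cc2O)cc1
F3 | step 5 | 1-[(4S)-5-(benzyloxy)-2,7-dihydroxy-4-phenyl-3,4-dihydro-2H-chromen-8-yl]-3-(4-methoxyphenyl)propan-1-one | COc1ccc(CCC(=O)c2c(O)cc(OCc3ccccc3)c3c2OC(O)C[C@H]3c2ccccc2)cc1
F4 | step 2 | (4S)-2-hydroxy-7-methyl-4-phenyl-3,4-dihydro-2H,5H-pyrano[4,3-b]pyran-5-one | Cc1cc2OC(O)C[C@@H](c3ccccc3)c2c(=O)o1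
F5 | step 2 | (4S)-2-methoxy-7-methyl-4-phenyl-3,4-dihydro-2H,5H-pyrano[4,3-b]pyran-5-one | Cc1cc2OC(OC)C[C@@H](c3ccccc3)c2c(=O)o1
F6 | step 2 | (4S)-2-methoxy-7-[4-(4-methoxyphenyl)-2-oxobutyl]-4-phenyl-3,4-dihydro-2H,5H-pyrano[4,3-b]pyran-5-one | COc1ccc(CCC(=O)Cc2cc3OC(OC)C[C@@H](c4ccccc4)c3c(=O)o2)cc1
F7 | step 1 | 4-hydroxy-6-[2-hydroxy-4-(4-methoxyphenyl)butyl]-2H-pyran-2-one | COc1ccc(CCC(O)Cc2cc(O)cc(=O)o2)cc1
F8 | step 4 | methyl (3S)-3-{2,4,6-trihydroxy-3-[3-(4-methoxyphenyl)propanoyl]phenyl}-3-phenylpropanoate | COc1ccc(CCC(=O)c2c(O)cc(O)c([C@@H](CC(=O)OC)c3ccccc3)c2O)cc1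
F9 | step 6 | (3S)-3-{6-(benzyloxy)-2,4-dihydroxy-3-[3-(4-methoxyphenyl)propanoyl]phenyl}-3-phenylpropanoic acid | COc1ccc(CCC(=O)c2c(O)cc(OCc3ccccc3)c([C@@H](CC(=O)O)c3ccccc3)c2O)cc1
A1 | alternative 1 | 3-(4-methoxyphenyl)-1-(2,4,6-trihydroxyphenyl)propan-1-one | COc1ccc(CCC(=O)c2c(O)cc(O)cc2O)cc1
A2 | alternative 1 | (4S)-5,7-dihydroxy-6-[3-(4-methoxyphenyl)propanoyl]-4-phenyl-3,4-dihydro-2H-chromen-2-one | COc1ccc(CCC(=O)c2c(O)cc3OC(=O)C[C@@H](c4ccccc4)c3c2O)cc1
A3 | alternative 2 | 5,7-bis(benzyloxy)-8-[3-(4-methoxyphenyl)propanoyl]-2H-chromen-2-one | COc1ccc(CCC(=O)c2c(OCc3ccccc3)cc(OCc3ccccc3)c3ccc(=O)oc23)cc1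
A4 | alternative 3 | methyl 3-{(4S)-6-[4-(4-methoxyphenyl)-2-oxobutyl]-2-oxo-4-phenyl-3,4-dihydro-2H-pyran-5-yl}-3-oxopropanoate | COC(=O)CC(=O)C1=C(CC(=O)CCc2ccc(OC)cc2)OC(=O)C[C@H]1c1ccccc1
A5 | alternative 3 | methyl 9-(4-methoxyphenyl)-3,5,7-trioxononanoate | COC(=O)CC(=O)CC(=O)CC(=O)CCc1ccc(OC)cc1
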